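**Retrosynthetic overview**

1. The route rests on the benzene ring of the indenone (C3a, C4, C5, C6, C7, C7a). C3a, C7a, C7 and C6 are taken from C7a, C4a, C4 and C3 of a cyclopentanone-fused 2-pyranone that already carries the C1 ketone, the 7-methyl and the 6-azulenyl group; C4 and C5 come from an enamine, with loss of CO2 and pyrrolidine.
2. Late stage: CHO from CH2OH (carried as CH2OTBS); the C2–azulenyl bond and C2=C3 from acid-catalysed addition of guaiazulene to a 3-methylindane-1,2-dione and dehydration; the C3 methyl from cuprate addition to the indenone made from the indanone.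
3. Key disconnection: the indanone benzene ring is opened to the fused pyranone and the (E)-pyrrolidine enamine of 3-(silyloxy)propanal (Diels–Alder, C3a–C4 and C5–C6).
4. Pyranone from ethyl 2-(guaiazulen-3-yl)acetoacetate and cyclopentane-1,3-dione (Pechmann-type condensation); the keto ester from guaiazulene and ethyl diazoacetoacetate (Rh carbenoid C–H insertion).
5. Ring order: five-membered ketone ring (purchased) → pyranone ring → benzene ring (key step) → indenone C2=C3 last.

Key step: step 5

Remark: guaiazulen-3-yl means 5-isopropyl-3,8-dimethylazulen-1-yl; the formyl carbon is carried as a TBS-protected hydroxymethyl group because an aryl acetal or aldehyde would be attacked by guaiazulene under the acid of step 10, and a 3,3-dialkoxy enamine would act as a vinylogous amide acetal toward the acidic ring CH2 groups of the pyranone.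

**Route**

Step 1
Reactants: 1 ethyl acetoacetate
Product: 2 ethyl 2-diazo-3-oxobutanoate
Conditions: 4-acetamidobenzenesulfonyl azide, Et3N, MeCN, 0 °C to rt
Reagents that add atoms: 4-acetamidobenzenesulfonyl azide, CC(=O)Nc1ccc(cc1)S(=O)(=O)N=[N+]=[N-]
Why: Regitz diazo transfer to the doubly activated methylene of a β-keto ester is a standard reaction.

Step 2
Reactants: 2 ethyl 2-diazo-3-oxobutanoate; 3 guaiazulene
Product: 4 ethyl 2-(guaiazulen-3-yl)-3-oxobutanoate (racemic, keto–enol mixture)
Conditions: Rh2(OAc)4 (1 mol %), ClCH2CH2Cl, 70 °C, slow addition of 2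
Reagents that add atoms: none
Why: Metal-carbenoid C–H alkylation of an azulene: the electrophilic Rh carbenoid is attacked by C3, the only free nucleophilic position of the five-membered ring (C1 is methylated), and proton transfer in the tropylium-type zwitterion should give the formal C–H insertion product.

Step 3
Reactants: 4 ethyl 2-(guaiazulen-3-yl)-3-oxobutanoate; 5 cyclopentane-1,3-dione
Product: 7 3-(guaiazulen-3-yl)-4-methyl-6,7-dihydrocyclopenta[b]pyran-2,5-dione, via Knoevenagel dienol ester 6 (not isolated)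
Conditions: TsOH·H2O (0.2 equiv), toluene, reflux, Dean–Stark trap
Reagents that add atoms: none
Why: Pechmann-type condensation: acid-catalysed Knoevenagel attack of C2 of the dione enol on the ketone carbonyl, then lactonisation of the dienol onto the ester, as cyclic 1,3-diones and β-keto esters give fused 2-pyranones; protic acid directs C–C bond formation to the ketone and so to the 2-pyranone and not the 4-pyranone.

Step 4
Reactants: 8 3-(tert-butyldimethylsilyloxy)propanal; 9 pyrrolidine
Product: 10 (E)-1-[3-(tert-butyldimethylsilyloxy)prop-1-en-1-yl]pyrrolidine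
Conditions: K2CO3 (anhydrous), Et2O, 0 °C to rt; filtered, concentrated, used at once
Reagents that add atoms: none
Why: Enamine condensation of an aldehyde with a secondary amine under dehydrating conditions should give the thermodynamically preferred (E)-enamine, which is used without storage because a γ-silyloxy enamine can slowly lose silanolate.

Step 5
Reactants: 7 3-(guaiazulen-3-yl)-4-methyl-6,7-dihydrocyclopenta[b]pyran-2,5-dione; 10 (E)-1-[3-(tert-butyldimethylsilyloxy)prop-1-en-1-yl]pyrrolidine
Product: 13 4-[(tert-butyldimethylsilyloxy)methyl]-6-(guaiazulen-3-yl)-7-methylindan-1-one, via bridged lactone cycloadduct 11 (not isolated), via aminocyclohexadiene 12 (not isolated)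
Conditions: 10 (3 equiv), toluene, 100 °C, sealed tube; then AcOH, rt
Reagents that add atoms: none
Why: Inverse-electron-demand Diels–Alder reaction in which the nucleophilic β-carbon of the enamine bonds to C7a of the pyranone (β to the ring ketone and δ to the lactone carbonyl) and the aminomethine carbon then closes onto C3 to give the bridged lactone 11. Cycloreversion expels CO2 to give 12, and elimination of pyrrolidine, completed by the acetic acid treatment, aromatises the ring. The closest known reaction type is the benzene synthesis from coumalates and other 5-acyl-2-pyranones with enamines, enol ethers or ketene acetals. The benzene ring is closed by an intermolecular [4+2] addition that forms C3a–C4 and C5–C6 (indanone numbering) as a six-membered carbocycle, the lactone bridge being lost. The stereocentres of 11 and 12 disappear on aromatisation, so none has to be controlled. The step needs only regioselectivity, which the polarity match between the enamine β-carbon and the doubly activated C7a secures; the twisted azulenyl group at C3 slows the closure, which heat and excess enamine are meant to offset.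

Step 6
Reactants: 13 4-[(tert-butyldimethylsilyloxy)methyl]-6-(guaiazulen-3-yl)-7-methylindan-1-one
Product: 16 4-[(tert-butyldimethylsilyloxy)methyl]-6-(guaiazulen-3-yl)-7-methyl-1H-inden-1-one, via lithium enolate 14 (not isolated), via sulfilimine adduct 15 (not isolated)
Conditions: LiN(SiMe3)2, THF, −78 °C; then N-tert-butylbenzenesulfinimidoyl chloride, −78 °C; product used directly
Reagents that add atoms: none
Why: Mukaiyama dehydrogenation: the enolate is sulfenylated at C2 and the sulfilimine undergoes syn-elimination at low temperature, so no oxidant that would attack the azulene is needed, and the silylamide base deprotonates the ketone and not the acidic 4-methyl group of the azulene.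

Step 7
Reactants: 16 4-[(tert-butyldimethylsilyloxy)methyl]-6-(guaiazulen-3-yl)-7-methyl-1H-inden-1-one
Product: 18 4-[(tert-butyldimethylsilyloxy)methyl]-6-(guaiazulen-3-yl)-3,7-dimethylindan-1-one (racemic), via lithium enolate 17 (not isolated)
Conditions: Me2CuLi (from CuI and 2 MeLi), Et2O, −78 to −40 °C; then aq NH4Cl
Reagents that add atoms: lithium dimethylcuprate, [Li+].C[Cu-]C (formed from methyllithium, [Li]C, and CuI)
Why: Gilman cuprate 1,4-addition to the unsubstituted β-carbon C3 of the indenone; the new C3 stereocentre is formed racemic and is removed when C2=C3 is made in step 10.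

Step 8
Reactants: 18 4-[(tert-butyldimethylsilyloxy)methyl]-6-(guaiazulen-3-yl)-3,7-dimethylindan-1-one
Product: 20 4-[(tert-butyldimethylsilyloxy)methyl]-6-(guaiazulen-3-yl)-2-hydroxy-3,7-dimethylindan-1-one (diastereomer mixture, trans expected to predominate, racemic), via potassium enolate 19 (not isolated)
Conditions: KN(SiMe3)2, THF, −78 °C; then 3-phenyl-2-(phenylsulfonyl)oxaziridine, −78 °C; aq NH4Cl
Reagents that add atoms: 3-phenyl-2-(phenylsulfonyl)oxaziridine, O=S(=O)(c1ccccc1)N1OC1c1ccccc1
Why: Davis enolate hydroxylation at C2, the only α-position with hydrogens; oxygen should arrive anti to the 3-methyl group, but the C2 configuration is irrelevant because C2 becomes a carbonyl in step 9.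

Step 9
Reactants: 20 4-[(tert-butyldimethylsilyloxy)methyl]-6-(guaiazulen-3-yl)-2-hydroxy-3,7-dimethylindan-1-one
Product: 21 4-[(tert-butyldimethylsilyloxy)methyl]-6-(guaiazulen-3-yl)-3,7-dimethylindane-1,2-dione (racemic, enolisable; used crude)
Conditions: Dess–Martin periodinane, CH2Cl2, 0 °C to rt
Reagents that add atoms: none
Why: Dess–Martin oxidation of an α-hydroxy ketone to the 1,2-dione under nearly neutral conditions that the azulene and the silyl ether should tolerate.

Step 10
Reactants: 21 4-[(tert-butyldimethylsilyloxy)methyl]-6-(guaiazulen-3-yl)-3,7-dimethylindane-1,2-dione; 3 guaiazulene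
Product: 24 2,6-bis(guaiazulen-3-yl)-4-(hydroxymethyl)-3,7-dimethyl-1H-inden-1-one, via tertiary carbinol 22 (not isolated), via silyl ether indenone 23 (not isolated)
Conditions: 3 (1.05 equiv), TsOH·H2O (0.2 equiv), CH2Cl2, rt; then MeOH, TsOH·H2O, rt
Reagents that add atoms: none
Why: Acid-catalysed Friedel–Crafts hydroxyalkylation: C3 of guaiazulene adds to the unconjugated C2 carbonyl (C1 is conjugated and flanked by the 7-methyl), the azulenyl-stabilised cation from carbinol 22 loses the C3 proton (E1 dehydration) to give the indenone, and acidic methanol then cleaves the primary TBS ether, with no acetal or aldehyde present to compete for guaiazulene.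

Step 11
Reactants: 24 2,6-bis(guaiazulen-3-yl)-4-(hydroxymethyl)-3,7-dimethyl-1H-inden-1-one
Product: 25 2,6-bis(guaiazulen-3-yl)-3,7-dimethyl-1-oxo-1H-indene-4-carbaldehyde (CNP0222726.0)
Conditions: activated MnO2 (excess), CH2Cl2, rt
Reagents that add atoms: none
Why: MnO2 oxidation of a benzylic alcohol to the aldehyde, a mild heterogeneous oxidation commonly applied to azulenylmethanols and expected to leave the enone and the alkyl groups untouched.

**Compound list**

1 | ethyl acetoacetate | CCOC(=O)CC(C)=O | starting material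
2 | ethyl 2-diazo-3-oxobutanoate | CCOC(=O)C(=[N+]=[N-])C(C)=O | intermediate
3 | guaiazulene (7-isopropyl-1,4-dimethylazulene) | Cc1ccc2c(C)ccc(C(C)C)cc1-2 | starting material
4 | ethyl 2-(guaiazulen-3-yl)-3-oxobutanoate (racemic) | CCOC(=O)C(C(C)=O)c1cc(C)c2cc(C(C)C)ccc(C)c1-2 | intermediate
5 | cyclopentane-1,3-dione | O=C1CCC(=O)C1 | starting material
6 | ethyl (Z)-2-(guaiazulen-3-yl)-3-(2-hydroxy-5-oxocyclopent-1-en-1-yl)but-2-enoate (not isolated) | CCOC(=O)/C(c1cc(C)c2cc(C(C)C)ccc(C)c1-2)=C(C)\C1=C(O)CCC1=O | intermediate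
7 | 3-(guaiazulen-3-yl)-4-methyl-6,7-dihydrocyclopenta[b]pyran-2,5-dione | CC1=C(c2cc(C)c3cc(C(C)C)ccc(C)c2-3)C(=O)OC2=C1C(=O)CC2 | intermediate
8 | 3-(tert-butyldimethylsilyloxy)propanal | CC(C)(C)[Si](C)(C)OCCC=O | starting material
9 | pyrrolidine | C1CCNC1 | starting material
10 | (E)-1-[3-(tert-butyldimethylsilyloxy)prop-1-en-1-yl]pyrrolidine | CC(C)(C)[Si](C)(C)OC/C=C/N1CCCC1 | intermediate
11 | bridged lactone cycloadduct of 7 and 10 (2-oxabicyclo[2.2.2]oct-5-en-3-one fused to the cyclopentanone; amino and silyloxymethyl groups trans, endo/exo mixture, racemic; not isolated) | O=C1OC23CCC(=O)C2=C(C)C1(c1cc(C)c2cc(C(C)C)ccc(C)c1-2)C(N1CCCC1)C3CO[Si](C)(C)C(C)(C)C | intermediate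
12 | 4-[(tert-butyldimethylsilyloxy)methyl]-6-(guaiazulen-3-yl)-7-methyl-5-(pyrrolidin-1-yl)-2,3,4,5-tetrahydro-1H-inden-1-one (trans, racemic; not isolated) | CC1=C(c2cc(C)c3cc(C(C)C)ccc(C)c2-3)C(N2CCCC2)C(CO[Si](C)(C)C(C)(C)C)C2=C1C(=O)CC2 | intermediate
13 | 4-[(tert-butyldimethylsilyloxy)methyl]-6-(guaiazulen-3-yl)-7-methylindan-1-one | CC(C)(C)[Si](C)(C)OCc1cc(-c2cc(C)c3cc(C(C)C)ccc(C)c2-3)c(C)c2c1CCC2=O | intermediate
14 | lithium enolate of 13 (not isolated) | [Li]OC1=CCc2c(CO[Si](C)(C)C(C)(C)C)cc(-c3cc(C)c4cc(C(C)C)ccc(C)c3-4)c(C)c12 | intermediate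
15 | 2-(N-tert-butyl-S-phenylsulfinimidoyl) derivative of 13 (racemic; not isolated) | CC(C)(C)N=S(c1ccccc1)C1Cc2c(CO[Si](C)(C)C(C)(C)C)cc(-c3cc(C)c4cc(C(C)C)ccc(C)c3-4)c(C)c2C1=O | intermediate
16 | 4-[(tert-butyldimethylsilyloxy)methyl]-6-(guaiazulen-3-yl)-7-methyl-1H-inden-1-one | CC(C)(C)[Si](C)(C)OCc1cc(-c2cc(C)c3cc(C(C)C)ccc(C)c2-3)c(C)c2c1C=CC2=O | intermediate
17 | lithium enolate of 18 (not isolated) | [Li]OC1=CC(C)c2c(CO[Si](C)(C)C(C)(C)C)cc(-c3cc(C)c4cc(C(C)C)ccc(C)c3-4)c(C)c12 | intermediate
18 | 4-[(tert-butyldimethylsilyloxy)methyl]-6-(guaiazulen-3-yl)-3,7-dimethylindan-1-one (racemic) | CC(C)(C)[Si](C)(C)OCc1cc(-c2cc(C)c3cc(C(C)C)ccc(C)c2-3)c(C)c2c1C(C)CC2=O | intermediate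
19 | potassium enolate of 18 (not isolated) | [K]OC1=CC(C)c2c(CO[Si](C)(C)C(C)(C)C)cc(-c3cc(C)c4cc(C(C)C)ccc(C)c3-4)c(C)c12 | intermediate
20 | 4-[(tert-butyldimethylsilyloxy)methyl]-6-(guaiazulen-3-yl)-2-hydroxy-3,7-dimethylindan-1-one (diastereomer mixture, racemic) | CC(C)(C)[Si](C)(C)OCc1cc(-c2cc(C)c3cc(C(C)C)ccc(C)c2-3)c(C)c2c1C(C)C(O)C2=O | intermediate
21 | 4-[(tert-butyldimethylsilyloxy)methyl]-6-(guaiazulen-3-yl)-3,7-dimethylindane-1,2-dione (racemic) | CC(C)(C)[Si](C)(C)OCc1cc(-c2cc(C)c3cc(C(C)C)ccc(C)c2-3)c(C)c2c1C(C)C(=O)C2=O | intermediate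
22 | 4-[(tert-butyldimethylsilyloxy)methyl]-2,6-bis(guaiazulen-3-yl)-2-hydroxy-3,7-dimethylindan-1-one (diastereomer mixture; not isolated) | CC(C)(C)[Si](C)(C)OCc1cc(-c2cc(C)c3cc(C(C)C)ccc(C)c2-3)c(C)c2c1C(C)C(O)(c1cc(C)c3cc(C(C)C)ccc(C)c1-3)C2=O | intermediate
23 | 4-[(tert-butyldimethylsilyloxy)methyl]-2,6-bis(guaiazulen-3-yl)-3,7-dimethyl-1H-inden-1-one (not isolated) | CC(C)(C)[Si](C)(C)OCc1cc(-c2cc(C)c3cc(C(C)C)ccc(C)c2-3)c(C)c2c1C(C)=C(c1cc(C)c3cc(C(C)C)ccc(C)c1-3)C2=O | intermediate
24 | 2,6-bis(guaiazulen-3-yl)-4-(hydroxymethyl)-3,7-dimethyl-1H-inden-1-one | OCc1cc(-c2cc(C)c3cc(C(C)C)ccc(C)c2-3)c(C)c2c1C(C)=C(c1cc(C)c3cc(C(C)C)ccc(C)c1-3)C2=O | intermediate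
25 | 2,6-bis(guaiazulen-3-yl)-3,7-dimethyl-1-oxo-1H-indene-4-carbaldehyde (CNP0222726.0; no stereocentres) | CC1=C(c2cc(C)c3cc(C(C)C)ccc(C)c2-3)C(=O)c2c(C)c(-c3cc(C)c4cc(C(C)C)ccc(C)c3-4)cc(C=O)c21 | target

**Step count**

Total: 11 steps. Longest linear sequence: 10 steps (steps 1, 2, 3, 5, 6, 7, 8, 9, 10, 11); step 4 is the convergent branch.

**Steps most likely to fail, with fallbacks**

Step 5. The cycloaddition may stall because both diene termini are fully substituted. Meanwhile the γ-silyloxy enamine may be consumed by loss of silanolate to a propeniminium ion, and the pyrrolidine released may open the lactone of unreacted pyranone. The fallback sets out from 7 and uses a neutral enol ether in place of the enamine. Heating 7 with commercial (E)-1,3,3-trimethoxyprop-1-ene (CO/C=C/C(OC)OC) in a sealed tube at 150 °C, or at about 10 kbar, is the known 2-pyranone/enol ether Diels–Alder reaction with loss of CO2 and methanol. The enol ether carbon β to oxygen bonds to C7a, so the regiochemistry is unchanged, and the product should be 4-(dimethoxymethyl)-6-(guaiazulen-3-yl)-7-methylindan-1-one F1. Hydrolysis with PPTS in acetone/water should give 6-(guaiazulen-3-yl)-7-methyl-1-oxoindane-4-carbaldehyde F2. Reduction of the aldehyde in preference to the hindered aryl ketone with NaBH4 in EtOH/CH2Cl2 at −78 °C should give 6-(guaiazulen-3-yl)-4-(hydroxymethyl)-7-methylindan-1-one F3. Silylation with TBSCl and imidazole in DMF comes back to the route at 13.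

Step 3. The Knoevenagel attack on the hindered, largely enolised ketone of 4 may be too slow. Transesterification followed by O-to-C acyl shift would then lead toward the isomeric 4-pyranone, or the azulene may degrade on long heating with acid. The fallback sets out from 4 and forms the C3–C4 bond of the pyranone by an intramolecular aldol condensation instead. Retro-Claisen deacetylation of 4 (NaOEt, EtOH) should give ethyl (guaiazulen-3-yl)acetate F4, and saponification (LiOH, THF/H2O, then mild acid) should give (guaiazulen-3-yl)acetic acid F5. Esterification of the enol of commercial 2-acetylcyclopentane-1,3-dione (CC(=O)C1C(=O)CCC1=O) with DCC and catalytic DMAP in CH2Cl2 should give 2-acetyl-3-oxocyclopent-1-en-1-yl (guaiazulen-3-yl)acetate F6. Base-induced aldol condensation of the arylacetate CH2 onto the acetyl carbonyl (Et3N, toluene, 80 °C; Kostanecki-type, as for 3-aryl-4-methylcoumarins) comes back to the route at 7.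

Step 10. Addition to the C2 carbonyl may be retarded by the adjacent 3-methyl group and by enolisation of the dione toward C3. That would leave time for self-condensation of the dione or for a second attack of guaiazulene on the azulenyl-stabilised cation. The fallback sets out from 13 and brings in the azulene before the methyl group, when C2 is less hindered. Enolate hydroxylation of 13 (KN(SiMe3)2, Davis oxaziridine) should give 4-[(tert-butyldimethylsilyloxy)methyl]-6-(guaiazulen-3-yl)-2-hydroxy-7-methylindan-1-one F7, and Dess–Martin oxidation should give 4-[(tert-butyldimethylsilyloxy)methyl]-6-(guaiazulen-3-yl)-7-methylindane-1,2-dione F8. Guaiazulene with catalytic TsOH in CH2Cl2 should then add at C2 and dehydrate to 4-[(tert-butyldimethylsilyloxy)methyl]-2,6-bis(guaiazulen-3-yl)-7-methyl-1H-inden-1-one F9. Conjugate addition of Me2CuLi should give 4-[(tert-butyldimethylsilyloxy)methyl]-2,6-bis(guaiazulen-3-yl)-3,7-dimethylindan-1-one F10. Dehydrogenation of its lithium enolate with N-tert-butylbenzenesulfinimidoyl chloride comes back to the route at 23, which is desilylated with TsOH in methanol as in the second stage of step 10.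

**Further compounds**

F1 | step 5 | 4-(dimethoxymethyl)-6-(guaiazulen-3-yl)-7-methylindan-1-one | COC(OC)c1cc(-c2cc(C)c3cc(C(C)C)ccc(C)c2-3)c(C)c2c1CCC2=O
F2 | step 5 | 6-(guaiazulen-3-yl)-7-methyl-1-oxoindane-4-carbaldehyde | O=Cc1cc(-c2cc(C)c3cc(C(C)C)ccc(C)c2-3)c(C)c2c1CCC2=O
F3 | step 5 | 6-(guaiazulen-3-yl)-4-(hydroxymethyl)-7-methylindan-1-one | OCc1cc(-c2cc(C)c3cc(C(C)C)ccc(C)c2-3)c(C)c2c1CCC2=O
F4 | step 3 | ethyl (guaiazulen-3-yl)acetate | CCOC(=O)Cc1cc(C)c2cc(C(C)C)ccc(C)c1-2
F5 | step 3 | (guaiazulen-3-yl)acetic acid | OC(=O)Cc1cc(C)c2cc(C(C)C)ccc(C)c1-2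
F6 | step 3 | 2-acetyl-3-oxocyclopent-1-en-1-yl (guaiazulen-3-yl)acetate | CC(=O)C1=C(OC(=O)Cc2cc(C)c3cc(C(C)C)ccc(C)c2-3)CCC1=O
F7 | step 10 | 4-[(tert-butyldimethylsilyloxy)methyl]-6-(guaiazulen-3-yl)-2-hydroxy-7-methylindan-1-one (racemic) | CC(C)(C)[Si](C)(C)OCc1cc(-c2cc(C)c3cc(C(C)C)ccc(C)c2-3)c(C)c2c1CC(O)C2=O
F8 | step 10 | 4-[(tert-butyldimethylsilyloxy)methyl]-6-(guaiazulen-3-yl)-7-methylindane-1,2-dione | CC(C)(C)[Si](C)(C)OCc1cc(-c2cc(C)c3cc(C(C)C)ccc(C)c2-3)c(C)c2c1CC(=O)C2=O
F9 | step 10 | 4-[(tert-butyldimethylsilyloxy)methyl]-2,6-bis(guaiazulen-3-yl)-7-methyl-1H-inden-1-one | CC(C)(C)[Si](C)(C)OCc1cc(-c2cc(C)c3cc(C(C)C)ccc(C)c2-3)c(C)c2c1C=C(c1cc(C)c3cc(C(C)C)ccc(C)c1-3)C2=O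
F10 | step 10 | 4-[(tert-butyldimethylsilyloxy)methyl]-2,6-bis(guaiazulen-3-yl)-3,7-dimethylindan-1-one (diastereomer mixture, racemic) | CC(C)(C)[Si](C)(C)OCc1cc(-c2cc(C)c3cc(C(C)C)ccc(C)c2-3)c(C)c2c1C(C)C(c1cc(C)c3cc(C(C)C)ccc(C)c1-3)C2=O
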